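**Retrosynthetic overview**
1. Ring locants: C1 ring ketone, C2 acyl-bearing carbon, C3 enol carbon, C4 prenyl-bearing carbon, C5 enol carbon, C6 diprenyl carbon. The last step only frees the C5 oxygen from a TIPS group.
2. Key disconnection: C2–C3 and C1–C6 are made together. C3–C4–C5–C6 comes as a 2,4,4-triprenyl-3-siloxycyclobut-2-enone (temporary C3–C6 bond). C1–C2 plus the side chain comes as a 5-magnesiated 6-(2-phenylethyl)-1,3-dioxin-4-one, a masked acylketene anion (temporary acetonide ring).
3. Enabling feature: the six-membered ring is a non-aromatic cyclohexane-1,3,5-trione, formally a cyclic trimer of three ketenes. Its quaternary C6 carries two identical prenyl groups and lies between the oxygenated carbons C1 and C5. C6 can therefore be the γ-terminus of a C3-oxido dienolate released from a cyclobutene, and the sense of rotation at C6 does not matter.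
4. The cyclobutenone comes from a [2+2] cycloaddition of diprenylketene (malonate route) with the TIPS ynol ether of prenylketene. The dioxinone comes from γ-benzylation and α-iodination of the commercial acetone adduct of diketene.
5. Ring order: the four-membered ring is formed first (step 6). It is then expanded by two carbons to the six-membered ring, with destruction of the dioxinone ring (step 9).

Key step: step 9

Remark: the target has no stereocentre and exists as rapidly interconverting enol tautomers; every β-triketone is drawn in the tautomer of the given structure.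

**Step 1**
Reactants: 1 diethyl malonate; 2 prenyl bromide (1-bromo-3-methylbut-2-ene)
Product: 4 diethyl 2,2-bis(3-methylbut-2-enyl)malonate, via diethyl prenylmalonate 3 (not isolated)
Conditions: NaH (2.3 equiv), 2 (2.3 equiv), THF/DMF, 0 °C to rt
Reagents that add atoms: none
Why: Double alkylation of the malonate enolate (malonic ester synthesis) with a reactive primary allylic bromide should proceed by SN2 at the unhindered terminus, and no stereocentre is formed.

**Step 2**
Reactants: 4 diethyl 2,2-bis(3-methylbut-2-enyl)malonate
Product: 5 ethyl 5-methyl-2-(3-methylbut-2-enyl)hex-4-enoate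
Conditions: LiCl, H2O, DMSO, 160 °C
Reagents that add atoms: none
Why: The Krapcho dealkoxycarbonylation removes one ester under neutral conditions, so the acid-sensitive prenyl groups are not exposed to a hot free malonic acid.

**Step 3**
Reactants: 5 ethyl 5-methyl-2-(3-methylbut-2-enyl)hex-4-enoate
Product: 6 5-methyl-2-(3-methylbut-2-enyl)hex-4-enoic acid (diprenylacetic acid)
Conditions: KOH, EtOH/H2O, 70 °C; then cold 1 M HCl
Reagents that add atoms: potassium hydroxide, [K+].[OH-]
Why: Ordinary ester saponification followed by cold, brief acidification should leave the trisubstituted alkenes untouched.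

**Step 4**
Reactants: 2 prenyl bromide; 7 ethynylmagnesium bromide
Product: 8 5-methylhex-4-en-1-yne
Conditions: CuCl (5 mol %), excess 7, THF, 0 to 40 °C; distillation
Reagents that add atoms: none
Why: Copper-catalysed allylic substitution of an alkynyl Grignard reagent should take place at the primary terminus of prenyl bromide (SN2 mode) and give the skipped enyne.

**Step 5**
Reactants: 8 5-methylhex-4-en-1-yne
Product: 11 triisopropyl[(5-methylhex-4-en-1-yn-1-yl)oxy]silane, via lithium acetylide 9 (not isolated), via lithium ynolate 10 (not isolated)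
Conditions: n-BuLi, THF, −78 °C; t-BuOOLi [from t-BuOOH and LiN(SiMe3)2], THF, −78 to 0 °C; TIPSOTf, −78 to 0 °C; then water
Reagents that add atoms: tert-butyl hydroperoxide, CC(C)(C)OO; triisopropylsilyl trifluoromethanesulfonate, CC(C)[Si](OS(=O)(=O)C(F)(F)F)(C(C)C)C(C)C
Why: Oxygenation of a lithium acetylide by lithium tert-butyl peroxide gives the ynolate, and the bulky oxophilic silyl triflate should silylate it on oxygen rather than on carbon (siloxyalkyne synthesis).

**Step 6**
Reactants: 6 diprenylacetic acid; 11 triisopropyl[(5-methylhex-4-en-1-yn-1-yl)oxy]silane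
Product: 14 2,4,4-tris(3-methylbut-2-enyl)-3-(triisopropylsilyloxy)cyclobut-2-en-1-one, via acid chloride 12 (not isolated), via diprenylketene 13 (not isolated)
Conditions: 1-chloro-N,N,2-trimethylprop-1-en-1-amine (1.0 equiv), CH2Cl2, 0 °C to rt; then 11, Et3N, toluene, rt to 45 °C
Reagents that add atoms: none
Why: HCl-free activation and dehydrochlorination give the ketene, and in its thermal [2+2] cycloaddition with the siloxyalkyne the ketene carbonyl carbon bonds to the nucleophilic alkyne carbon remote from oxygen, which fixes the regiochemistry without forming a stereocentre.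

**Step 7**
Reactants: 15 2,2,6-trimethyl-4H-1,3-dioxin-4-one; 16 benzyl bromide
Product: 18 2,2-dimethyl-6-(2-phenylethyl)-4H-1,3-dioxin-4-one, via lithium dienolate 17 (not isolated)
Conditions: LiN(iPr)2 (commercial solution), THF, −78 °C; DMPU, 16, −78 to −20 °C
Reagents that add atoms: none
Why: Vinylogous (γ-selective) alkylation of the dioxinone dienolate with a reactive benzylic halide in the presence of a polar cosolvent is an established way to extend the 6-methyl group.

**Step 8**
Reactants: 18 2,2-dimethyl-6-(2-phenylethyl)-4H-1,3-dioxin-4-one
Product: 19 5-iodo-2,2-dimethyl-6-(2-phenylethyl)-4H-1,3-dioxin-4-one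
Conditions: N-iodosuccinimide, AcOH, rt, dark
Reagents that add atoms: N-iodosuccinimide, O=C1CCC(=O)N1I
Why: Electrophilic iodination should occur at the α-carbon of the push–pull alkene, the only nucleophilic ring position, and the unactivated phenyl ring stays inert.

**Step 9**
Reactants: 19 5-iodo-2,2-dimethyl-6-(2-phenylethyl)-4H-1,3-dioxin-4-one; 14 2,4,4-tris(3-methylbut-2-enyl)-3-(triisopropylsilyloxy)cyclobut-2-en-1-one
Product: 23 3-hydroxy-4,6,6-tris(3-methylbut-2-enyl)-2-(3-phenylpropanoyl)-5-(triisopropylsilyloxy)cyclohexa-2,4-dien-1-one, via magnesiated dioxinone 20 (not isolated), via cyclobutenolate 21 (not isolated), via dienolate 22 (not isolated)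
Conditions: iPrMgCl·LiCl, THF, −40 °C; LaCl3·2LiCl, 14, −40 °C to rt, then 50 °C; cold 0.5 M HCl
Reagents that add atoms: none
Why: Proposed new method: iodine–magnesium exchange turns 19 into alkenylmagnesium 20, in effect the anion of (3-phenylpropanoyl)ketene with its enol and acid oxygens tied up as an acetonide so that the nucleophilic carbon C2 carries no hydrogen, and its LaCl3·2LiCl-assisted 1,2-addition to the strained, non-enolisable carbonyl C3 of 14 makes the C2–C3 bond and gives alkoxide 21. The oxido group then drives a conrotatory 4π electrocyclic opening of the cyclobutene that cleaves the temporary C3–C6 bond; the oxygen rotates outward, which places the dioxinonyl group cis to C5 in dienolate 22, and the two identical prenyl groups make the direction of rotation at C6 irrelevant. C6 of 22, at once the γ-carbon of the dienolate and the β-carbon of the silyl enol ether, attacks the dioxinone carbonyl C1 in a 6-(enolendo)-exo-trig Dieckmann-type closure of the carbocycle, and collapse with loss of acetone gives the magnesium β-triketonate of 23 as an irreversible sink; if this closure lags, further heating offers a second channel to the same bond, cycloreversion of the dioxinone to a dienylketene and 6π electrocyclisation. The closest known reaction types are the ring expansion of alkenylmetal adducts of cyclobutenones and squarate esters by charge-accelerated 4π opening and reclosure, the addition of 5-magnesiated dioxinones to aldehydes, and acyl transfer from dioxinones with loss of acetone, but their merger with a carbon acylation as the closing event is without direct precedent. No stereocentre has to be controlled, because the carbinol centre of racemic 21 is erased on ring opening and 23 is achiral. The step needs carbon over oxygen acylation and attack at C1 instead of conjugate attack, and the substrate secures both: the C5 oxygen is blocked by TIPS so that no 2-pyranone can form, the C3 oxido group points away from C1, C2 has no proton that could quench the dienolate, and conjugate addition to the oxygen-bearing alkene carbon of the dioxinone would join two fully substituted carbons reversibly.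

**Step 10**
Reactants: 23 3-hydroxy-4,6,6-tris(3-methylbut-2-enyl)-2-(3-phenylpropanoyl)-5-(triisopropylsilyloxy)cyclohexa-2,4-dien-1-one
Product: 24 helilupolone, 3,5-dihydroxy-4,6,6-tris(3-methylbut-2-enyl)-2-(3-phenylpropanoyl)cyclohexa-2,4-dien-1-one
Conditions: HF·pyridine, pyridine/THF, 0 °C, argon
Reagents that add atoms: none
Why: Fluoride-mediated cleavage of a silyl enol ether of a vinylogous acid is fast under buffered conditions that should leave the prenyl groups and the air-sensitive β-triketone intact.

**Compound list**
1 | diethyl malonate | CCOC(=O)CC(=O)OCC | starting material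
2 | prenyl bromide (1-bromo-3-methylbut-2-ene) | CC(C)=CCBr | starting material
3 | diethyl prenylmalonate (not isolated) | CCOC(=O)C(CC=C(C)C)C(=O)OCC | intermediate
4 | diethyl 2,2-bis(3-methylbut-2-enyl)malonate | CCOC(=O)C(CC=C(C)C)(CC=C(C)C)C(=O)OCC | intermediate
5 | ethyl 5-methyl-2-(3-methylbut-2-enyl)hex-4-enoate | CCOC(=O)C(CC=C(C)C)CC=C(C)C | intermediate
6 | 5-methyl-2-(3-methylbut-2-enyl)hex-4-enoic acid | OC(=O)C(CC=C(C)C)CC=C(C)C | intermediate
7 | ethynylmagnesium bromide | C#C[Mg]Br | starting material
8 | 5-methylhex-4-en-1-yne | C#CCC=C(C)C | intermediate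
9 | (5-methylhex-4-en-1-yn-1-yl)lithium (not isolated) | [Li]C#CCC=C(C)C | intermediate
10 | lithium 5-methylhex-4-en-1-yn-1-olate (not isolated) | [Li]OC#CCC=C(C)C | intermediate
11 | triisopropyl[(5-methylhex-4-en-1-yn-1-yl)oxy]silane | CC(C)=CCC#CO[Si](C(C)C)(C(C)C)C(C)C | intermediate
12 | 5-methyl-2-(3-methylbut-2-enyl)hex-4-enoyl chloride (not isolated) | ClC(=O)C(CC=C(C)C)CC=C(C)C | intermediate
13 | diprenylketene, 5-methyl-2-(3-methylbut-2-enyl)hexa-1,4-dien-1-one (not isolated) | O=C=C(CC=C(C)C)CC=C(C)C | intermediate
14 | 2,4,4-tris(3-methylbut-2-enyl)-3-(triisopropylsilyloxy)cyclobut-2-en-1-one | O=C1C(CC=C(C)C)=C(O[Si](C(C)C)(C(C)C)C(C)C)C1(CC=C(C)C)CC=C(C)C | intermediate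
15 | 2,2,6-trimethyl-4H-1,3-dioxin-4-one | CC1=CC(=O)OC(C)(C)O1 | starting material
16 | benzyl bromide | BrCc1ccccc1 | starting material
17 | lithium dienolate of 15 (not isolated) | C=C1C=C(O[Li])OC(C)(C)O1 | intermediate
18 | 2,2-dimethyl-6-(2-phenylethyl)-4H-1,3-dioxin-4-one | CC1(C)OC(=O)C=C(CCc2ccccc2)O1 | intermediate
19 | 5-iodo-2,2-dimethyl-6-(2-phenylethyl)-4H-1,3-dioxin-4-one | CC1(C)OC(=O)C(I)=C(CCc2ccccc2)O1 | intermediate
20 | 5-(chloromagnesio)-2,2-dimethyl-6-(2-phenylethyl)-4H-1,3-dioxin-4-one (not isolated) | CC1(C)OC(=O)C([Mg]Cl)=C(CCc2ccccc2)O1 | intermediate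
21 | chloromagnesium 1-(dioxinon-5-yl)-2,4,4-triprenyl-3-(triisopropylsilyloxy)cyclobut-2-en-1-olate, racemic (not isolated) | Cl[Mg]OC1(C2=C(CCc3ccccc3)OC(C)(C)OC2=O)C(CC=C(C)C)=C(O[Si](C(C)C)(C(C)C)C(C)C)C1(CC=C(C)C)CC=C(C)C | intermediate
22 | ring-opened chloromagnesium dienolate, oxido group trans to the siloxy-bearing carbon (not isolated) | Cl[Mg]O/C(C1=C(CCc2ccccc2)OC(C)(C)OC1=O)=C(\CC=C(C)C)C(O[Si](C(C)C)(C(C)C)C(C)C)=C(CC=C(C)C)CC=C(C)C | intermediate
23 | 3-hydroxy-4,6,6-tris(3-methylbut-2-enyl)-2-(3-phenylpropanoyl)-5-(triisopropylsilyloxy)cyclohexa-2,4-dien-1-one | CC(C)=CCC1=C(O[Si](C(C)C)(C(C)C)C(C)C)C(CC=C(C)C)(CC=C(C)C)C(=O)C(C(=O)CCc2ccccc2)=C1O | intermediate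
24 | helilupolone | CC(C)=CCC1=C(O)C(CC=C(C)C)(CC=C(C)C)C(=O)C(C(=O)CCc2ccccc2)=C1O | target

**Step count**
Total step count: 10.
Longest linear sequence: 6 steps (1, 2, 3, 6, 9, 10).

**Three steps most likely to fail**

Step 9. Three processes could go wrong:
- The 1,2-addition of the hindered, ester-stabilised alkenylmagnesium to a carbonyl flanked by a quaternary carbon may be slower than β-elimination of the reagent.
- The alkoxide may close on the lactone carbonyl before the ring opens.
- The alkoxide may take over the silyl group before the ring opens.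

The fallback uses known chemistry, sets out from prenyl bromide 2 and comes back at 24. Friedel–Crafts acylation of phloroglucinol with 3-phenylpropanoyl chloride (AlCl3, CH2Cl2/nitromethane) should give 1-(2,4,6-trihydroxyphenyl)-3-phenylpropan-1-one F1. Threefold base-mediated C-prenylation of F1 with 2 (NaOMe, MeOH, 0 °C) should then give 24 directly. The last alkylation takes place at an already prenylated ring carbon and dearomatises the ring. This reaction type is well established for acylphloroglucinols.

Step 6. The bulky internal siloxyalkyne may be lost to protonation by triethylammonium chloride, and ketene 13 to dimerisation, faster than the cycloaddition proceeds. The fallback sets out from acid chloride 12 and prenyl bromide 2 and comes back at 14.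
- Ethoxyacetylene is deprotonated (n-BuLi, THF/DMPU) and alkylated with 2 to give the more robust and less hindered 1-ethoxy-5-methylhex-4-en-1-yne F2.
- Cycloaddition of F2 with ketene 13 (from 12 and Et3N) should give 3-ethoxy-2,4,4-tris(3-methylbut-2-enyl)cyclobut-2-en-1-one F3.
- Mild hydrolysis (dilute HCl, THF) should give 2,2,4-tris(3-methylbut-2-enyl)cyclobutane-1,3-dione F4.
- The two carbonyl groups of F4 are equivalent, so O-silylation (TIPSOTf, Et3N) can lead only to 14.

Step 7. Competing α-alkylation, double alkylation and self-condensation of dienolate 17 may erode the γ-benzylation. The fallback sets out from benzyl bromide 16 and comes back at 18. The dianion of tert-butyl acetoacetate (NaH, then n-BuLi, THF, 0 °C) is alkylated at its terminal carbon with 16 to give tert-butyl 3-oxo-5-phenylpentanoate F5. Treatment of F5 with acetone, trifluoroacetic anhydride and trifluoroacetic acid should close the dioxinone ring of 18 with loss of the tert-butyl group.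

**Further compounds**
F1 | step 9 | 1-(2,4,6-trihydroxyphenyl)-3-phenylpropan-1-one | O=C(CCc1ccccc1)c1c(O)cc(O)cc1O
F2 | step 6 | 1-ethoxy-5-methylhex-4-en-1-yne | CCOC#CCC=C(C)C
F3 | step 6 | 3-ethoxy-2,4,4-tris(3-methylbut-2-enyl)cyclobut-2-en-1-one | CCOC1=C(CC=C(C)C)C(=O)C1(CC=C(C)C)CC=C(C)C
F4 | step 6 | 2,2,4-tris(3-methylbut-2-enyl)cyclobutane-1,3-dione | O=C1C(CC=C(C)C)C(=O)C1(CC=C(C)C)CC=C(C)C
F5 | step 7 | tert-butyl 3-oxo-5-phenylpentanoate | CC(C)(C)OC(=O)CC(=O)CCc1ccccc1
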